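Assumption: the SMILES is read as (3R,4R) in the lactone and (7''R,8''R) in the side chain, so OH and ring B are anti in the zigzag ring C–C7''–C8''–C9''. Ring A is the aryl of the C3 benzyl group, ring B the central aryl, ring C the carbinol aryl.

## Retrosynthetic overview
1. Target ⇒ tri-O-benzyl ether by global hydrogenolysis. Its C9''H2OH ⇒ a vinyl group by oxidative cleavage and reduction.
2. The C7''–C8'' bond and both side-chain stereocentres ⇒ a chair-type allylboration of O-benzylvanillin under chiral phosphoric acid control. The (E)-γ-aryl allylboronate comes from cross-metathesis on a 5'-vinyl dibenzylbutyrolactone.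
3. Dibenzylbutyrolactone ⇒ one-pot union of the ring B aryl Grignard, a cyclopropane-fused lactone (strain-release opening at its CH2) and the ring A benzyl bromide. Loss of the CO2Me activator follows, and C3 is set trans to C4 by equilibration.
4. Cyclopropane-fused lactone ⇒ (R)-epichlorohydrin + dimethyl malonate. The cyclopropane and the γ-lactone close in the same operation, which fixes C4.
5. Ring order: cyclopropane, then lactone, in one pot. The cyclopropane is spent later, the lactone is carried to the end, and the three arenes are bought.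

## Route

**Step 1**
Reactants: 1 (R)-epichlorohydrin; 2 dimethyl malonate
Product: 5 methyl (1S,5R)-2-oxo-3-oxabicyclo[3.1.0]hexane-1-carboxylate, via oxiranylmethyl malonate 3 (not isolated), via cyclopropylmethanol diester 4 (not isolated)
Conditions: NaOMe (1.0 equiv), MeOH, 0 °C → reflux, 16 h; distillation
Reagents that add atoms: none
Why: In this tandem alkylation/cyclopropanation/lactonisation the malonate anion opens the epoxide at CH2, the alkoxide re-closes on CH2Cl to give 3, a second deprotonation triggers a 3-exo-tet SN2 opening with clean inversion to give 4, and its alkoxide lactonises on the cis ester, so both rings form in one operation, the centre of 1 is relayed to C5 (R), and C1 (S) follows from the obligatory cis fusion.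

**Step 2**
Reactants: 6 5-bromo-2-hydroxy-3-methoxybenzaldehyde
Product: 7 2-(benzyloxy)-5-bromo-3-methoxybenzaldehyde
Conditions: BnBr, K2CO3, DMF, 60 °C
Reagents that add atoms: benzyl bromide, BrCc1ccccc1
Why: Williamson ether synthesis (SN2 O-alkylation of the phenoxide) masks the ring B phenol with a group that survives Grignard, metathesis and ozonolysis conditions, and no stereocentre is involved.

**Step 3**
Reactants: 7 2-(benzyloxy)-5-bromo-3-methoxybenzaldehyde
Product: 8 2-(benzyloxy)-5-bromo-1-ethenyl-3-methoxybenzene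
Conditions: Ph3PCH3Br, KOtBu, THF, 0 °C → 23 °C
Reagents that add atoms: methyltriphenylphosphonium bromide, [Br-].C[P+](c1ccccc1)(c1ccccc1)c1ccccc1
Why: Wittig methylenation of a non-enolisable aryl aldehyde gives the styrene whose α-carbon becomes C8'', and the aryl bromide is inert to the ylide.

**Step 4**
Reactants: 9 [4-(benzyloxy)-3-methoxyphenyl]methanol
Product: 10 1-(benzyloxy)-4-(bromomethyl)-2-methoxybenzene
Conditions: PBr3 (0.4 equiv), Et2O, 0 °C; used crude the same day
Reagents that add atoms: phosphorus tribromide, BrP(Br)Br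
Why: Bromodehydroxylation of an electron-rich benzylic alcohol through its phosphite ester (SN2) is fast at 0 °C and leaves the aryl ethers untouched.

**Step 5**
Reactants: 8 2-(benzyloxy)-5-bromo-1-ethenyl-3-methoxybenzene; 5 methyl (1S,5R)-2-oxo-3-oxabicyclo[3.1.0]hexane-1-carboxylate; 10 1-(benzyloxy)-4-(bromomethyl)-2-methoxybenzene
Product: 13 methyl (3R,4R)-3-[4-(benzyloxy)-3-methoxybenzyl]-4-[4-(benzyloxy)-3-ethenyl-5-methoxybenzyl]-2-oxooxolane-3-carboxylate, via aryl Grignard reagent 11 (not isolated), via bromomagnesium enolate 12 (not isolated)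
Conditions: 8, Mg, LiCl, THF, 25 °C; CuI (10 mol %), then 5 (1.1 equiv), −30 → 0 °C; then DMPU, 10 (1.2 equiv), Bu4NI (10 mol %), 0 → 40 °C
Reagents that add atoms: magnesium, [Mg] (kept only in 11 and 12)
Why: Copper-catalysed homoconjugate addition of the Grignard reagent to the doubly activated cyclopropane attacks the unsubstituted CH2 and breaks the C1–C6 bond, so the stereocentre (future C4, R) is untouched, and the released malonate-type enolate is C-benzylated in situ anti to the new arylmethyl group (tandem ring opening/enolate alkylation).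

**Step 6**
Reactants: 13 methyl (3R,4R)-3-[4-(benzyloxy)-3-methoxybenzyl]-4-[4-(benzyloxy)-3-ethenyl-5-methoxybenzyl]-2-oxooxolane-3-carboxylate
Product: 15 (3R,4R)-3-[4-(benzyloxy)-3-methoxybenzyl]-4-[4-(benzyloxy)-3-ethenyl-5-methoxybenzyl]oxolan-2-one, via cis epimer 14 (not isolated)
Conditions: LiCl (3 equiv), H2O (2 equiv), BHT (1 mol %), DMSO, 140 °C; then DBU (0.5 equiv), 100 °C
Reagents that add atoms: none
Why: Krapcho demethoxycarbonylation (chloride SN2 on the methyl ester, loss of CO2, protonation of the lactone enolate) followed by base epimerisation at the only acidic centre funnels 14 into the thermodynamically preferred trans-3,4-disubstituted lactone, which sets C3 (R) relative to the fixed C4 (R).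

**Step 7**
Reactants: 15 (3R,4R)-3-[4-(benzyloxy)-3-methoxybenzyl]-4-[4-(benzyloxy)-3-ethenyl-5-methoxybenzyl]oxolan-2-one; 16 4-(benzyloxy)-3-methoxybenzaldehyde
Product: 19 (3R,4R)-3-[4-(benzyloxy)-3-methoxybenzyl]-4-(4-(benzyloxy)-3-{(1R,2S)-1-[4-(benzyloxy)-3-methoxyphenyl]-1-hydroxybut-3-en-2-yl}-5-methoxybenzyl)oxolan-2-one, via allylboronate 17 (not isolated), via pinacol borate 18 (not isolated)
Conditions: allylB(pin) (2 equiv), second-generation Hoveyda–Grubbs catalyst RuCl2(SIMes)(=CH-C6H4-2-OiPr) (5 mol %), CH2Cl2, 40 °C; volatiles stripped in high vacuum; then 16 (2.5 equiv), (R)-TRIP [(R)-3,3'-bis(2,4,6-triisopropylphenyl)-1,1'-binaphthyl-2,2'-diyl hydrogen phosphate] (10 mol %), 4 Å MS, toluene, −30 → 0 °C; aq NaHCO3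
Reagents that add atoms: allylboronic acid pinacol ester, C=CCB1OC(C)(C)C(C)(C)O1
Why: Olefin cross-metathesis gives the (E)-γ-aryl allylboronate 17, and the chiral-phosphoric-acid-catalysed allylboration runs through a closed chair (Zimmerman–Traxler) transition state that turns E geometry into the anti relationship while (R)-TRIP exposes the Re face of 16, which sets C7'' (R) and C8'' (descriptor S here, R once vinyl has become CH2OH) under catalyst control.

**Step 8**
Reactants: 19 homoallylic alcohol from step 7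
Product: 21 (3R,4R)-3-[4-(benzyloxy)-3-methoxybenzyl]-4-(4-(benzyloxy)-3-{(1R,2R)-1-[4-(benzyloxy)-3-methoxyphenyl]-1,3-dihydroxypropan-2-yl}-5-methoxybenzyl)oxolan-2-one, via hydroxy aldehyde 20 (not isolated)
Conditions: O3, CH2Cl2–MeOH (4:1), −78 °C, Sudan Red 7B end-point; then NaBH4, −78 → 0 °C
Reagents that add atoms: ozone, [O-][O+]=O
Why: Ozonolysis (Criegee cleavage) of the only C=C bond, which reacts far faster than the alkoxyarenes, and immediate borohydride reduction of 20 in the cold turn vinyl into CH2OH before the α-aryl-β-hydroxy aldehyde can epimerise or undergo retro-aldol cleavage, so both side-chain centres and the lactone are kept.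

**Step 9**
Reactants: 21 tri-O-benzyl ether from step 8
Product: 22 (3R,4R)-4-(3-{(1R,2R)-1,3-dihydroxy-1-(4-hydroxy-3-methoxyphenyl)propan-2-yl}-4-hydroxy-5-methoxybenzyl)-3-(4-hydroxy-3-methoxybenzyl)oxolan-2-one (target)
Conditions: H2 (1 atm), Pd/C (10 wt %), EtOAc–EtOH, 23 °C, stopped after uptake of 3 equiv; neutral work-up
Reagents that add atoms: none
Why: Heterogeneous hydrogenolysis of the three aryl benzyl ethers under neutral conditions is much faster than C–O hydrogenolysis of the secondary benzylic alcohol, and no stereocentre is touched.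

## Compound list
1 | (R)-epichlorohydrin | ClC[C@H]1CO1 | starting material
2 | dimethyl malonate | COC(=O)CC(=O)OC | starting material
3 | dimethyl 2-{[(2R)-oxiran-2-yl]methyl}malonate | COC(=O)C(C[C@@H]1CO1)C(=O)OC | intermediate
4 | dimethyl (2R)-2-(hydroxymethyl)cyclopropane-1,1-dicarboxylate (sodium alkoxide in the flask, drawn neutral) | COC(=O)C1(C[C@H]1CO)C(=O)OC | intermediate
5 | methyl (1S,5R)-2-oxo-3-oxabicyclo[3.1.0]hexane-1-carboxylate | COC(=O)[C@]12C[C@H]1COC2=O | intermediate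
6 | 5-bromo-2-hydroxy-3-methoxybenzaldehyde | COc1cc(Br)cc(C=O)c1O | starting material
7 | 2-(benzyloxy)-5-bromo-3-methoxybenzaldehyde | COc1cc(Br)cc(C=O)c1OCc1ccccc1 | intermediate
8 | 2-(benzyloxy)-5-bromo-1-ethenyl-3-methoxybenzene | COc1cc(Br)cc(C=C)c1OCc1ccccc1 | intermediate
9 | [4-(benzyloxy)-3-methoxyphenyl]methanol | COc1cc(CO)ccc1OCc1ccccc1 | starting material
10 | 1-(benzyloxy)-4-(bromomethyl)-2-methoxybenzene | COc1cc(CBr)ccc1OCc1ccccc1 | intermediate
11 | [4-(benzyloxy)-3-ethenyl-5-methoxyphenyl]magnesium bromide | COc1cc([Mg]Br)cc(C=C)c1OCc1ccccc1 | intermediate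
12 | bromomagnesium enolate of methyl (4R)-4-[4-(benzyloxy)-3-ethenyl-5-methoxybenzyl]-2-oxooxolane-3-carboxylate | COC(=O)C1=C(O[Mg]Br)OC[C@@H]1Cc1cc(OC)c(OCc2ccccc2)c(C=C)c1 | intermediate
13 | methyl (3R,4R)-3-[4-(benzyloxy)-3-methoxybenzyl]-4-[4-(benzyloxy)-3-ethenyl-5-methoxybenzyl]-2-oxooxolane-3-carboxylate | COc1cc(C[C@@]2(C(=O)OC)C(=O)OC[C@@H]2Cc2cc(OC)c(OCc3ccccc3)c(C=C)c2)ccc1OCc1ccccc1 | intermediate
14 | (3S,4R) cis epimer of 15 | COc1cc(C[C@@H]2C(=O)OC[C@@H]2Cc2cc(OC)c(OCc3ccccc3)c(C=C)c2)ccc1OCc1ccccc1 | intermediate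
15 | (3R,4R)-3-[4-(benzyloxy)-3-methoxybenzyl]-4-[4-(benzyloxy)-3-ethenyl-5-methoxybenzyl]oxolan-2-one | COc1cc(C[C@H]2C(=O)OC[C@@H]2Cc2cc(OC)c(OCc3ccccc3)c(C=C)c2)ccc1OCc1ccccc1 | intermediate
16 | 4-(benzyloxy)-3-methoxybenzaldehyde | COc1cc(C=O)ccc1OCc1ccccc1 | starting material
17 | 15 with the vinyl group replaced by (E)-3-(4,4,5,5-tetramethyl-1,3,2-dioxaborolan-2-yl)prop-1-enyl | COc1cc(C[C@H]2C(=O)OC[C@@H]2Cc2cc(OC)c(OCc3ccccc3)c(/C=C/CB3OC(C)(C)C(C)(C)O3)c2)ccc1OCc1ccccc1 | intermediate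
18 | O-(pinacolboryl) derivative of 19 | COc1cc(C[C@H]2C(=O)OC[C@@H]2Cc2cc(OC)c(OCc3ccccc3)c([C@H](C=C)[C@@H](OB3OC(C)(C)C(C)(C)O3)c3ccc(OCc4ccccc4)c(OC)c3)c2)ccc1OCc1ccccc1 | intermediate
19 | anti homoallylic alcohol, side chain (1R,2S)-1-aryl-1-hydroxybut-3-en-2-yl on C5' of ring B | COc1cc(C[C@H]2C(=O)OC[C@@H]2Cc2cc(OC)c(OCc3ccccc3)c([C@H](C=C)[C@@H](O)c3ccc(OCc4ccccc4)c(OC)c3)c2)ccc1OCc1ccccc1 | intermediate
20 | (2S,3R)-3-hydroxy-2,3-diarylpropanal (vinyl of 19 cleaved to CHO) | COc1cc(C[C@H]2C(=O)OC[C@@H]2Cc2cc(OC)c(OCc3ccccc3)c([C@H](C=O)[C@@H](O)c3ccc(OCc4ccccc4)c(OC)c3)c2)ccc1OCc1ccccc1 | intermediate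
21 | tri-O-benzyl ether of the target, side chain (1R,2R) | COc1cc(C[C@H]2C(=O)OC[C@@H]2Cc2cc(OC)c(OCc3ccccc3)c([C@H](CO)[C@@H](O)c3ccc(OCc4ccccc4)c(OC)c3)c2)ccc1OCc1ccccc1 | intermediate
22 | CNP0109231.2 | COc1cc(C[C@H]2C(=O)OC[C@@H]2Cc2cc(OC)c(O)c([C@H](CO)[C@@H](O)c3ccc(O)c(OC)c3)c2)ccc1O | target

## Step count and risks
Total step count: 9. Longest linear sequence: 7 (6 → 7 → 8 → 13 → 15 → 19 → 21 → 22).

**Step 5.** The chelated magnesium enolate may be too sluggish toward 10, or may O-alkylate.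
- The fallback sets out from 12 and comes back at 15.
- Compound 12 is quenched with aq NH4Cl to give the ester lactone F1.
- The ester is removed first (LiCl, wet DMSO, 130 °C) to give the β-(arylmethyl) lactone F2.
- LiN(SiMe3)2 in THF at −78 °C gives its lithium enolate F3, which is alkylated with 10.
- C3 is now set by kinetic attack anti to the C4 substituent, so the quaternary centre and the equilibration are not needed, and 15 is obtained directly.

**Step 7.** The 2-alkoxystyrene can chelate ruthenium and slow the metathesis. Left-over allylboron species consume 16. The hindered γ-aryl boronate meets an electron-rich aldehyde.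
- The fallback sets out from 15 and comes back at 21. It replaces allylboration plus cleavage by an auxiliary-controlled aldol.
- 9-BBN in THF gives the B-alkyl borane F4, and NaBO3·4H2O oxidises it to the primary alcohol F5.
- TEMPO/PhI(OAc)2 in wet MeCN carries F5 through the arylacetaldehyde F6 to the arylacetic acid F7.
- DCC/DMAP coupling with (R)-4-benzyl-1,3-oxazolidin-2-one gives the imide F8.
- The Evans magnesium-catalysed anti aldol (MgCl2 10 mol %, Et3N, TMSCl, EtOAc, 16) goes through the chelated enolate and gives the silylated anti aldol F9.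
- TFA in MeOH frees the aldol F10.
- NaBH4 in THF–H2O reduces only the imide carbonyl and delivers 21.

**Step 8.** Ozone may attack the electron-rich rings or the benzyl ethers.
- The fallback sets out from 19 and comes back at 20.
- OsO4 (2 mol %)/NMO in acetone–H2O dihydroxylates the vinyl group to the triol F11, a mixture of epimers at the new carbinol carbon.
- NaIO4 on silica in CH2Cl2 cleaves only the terminal 1,2-glycol, because the C7'' hydroxyl is 1,3-related. This gives 20.
- Compound 20 is reduced at once with NaBH4 to give 21.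

## Further compounds
F1 | step 5 | methyl (4R)-4-[4-(benzyloxy)-3-ethenyl-5-methoxybenzyl]-2-oxooxolane-3-carboxylate (C3 epimers) | COC(=O)C1C(=O)OC[C@@H]1Cc1cc(OC)c(OCc2ccccc2)c(C=C)c1
F2 | step 5 | (4R)-4-[4-(benzyloxy)-3-ethenyl-5-methoxybenzyl]oxolan-2-one | C1C(=O)OC[C@@H]1Cc1cc(OC)c(OCc2ccccc2)c(C=C)c1
F3 | step 5 | lithium enolate of F2 | C1=C(O[Li])OC[C@@H]1Cc1cc(OC)c(OCc2ccccc2)c(C=C)c1
F4 | step 7 | 15 with vinyl replaced by 2-(9-borabicyclo[3.3.1]nonan-9-yl)ethyl | COc1cc(C[C@H]2C(=O)OC[C@@H]2Cc2cc(OC)c(OCc3ccccc3)c(CCB3C4CCCC3CCC4)c2)ccc1OCc1ccccc1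
F5 | step 7 | 15 with vinyl replaced by 2-hydroxyethyl | COc1cc(C[C@H]2C(=O)OC[C@@H]2Cc2cc(OC)c(OCc3ccccc3)c(CCO)c2)ccc1OCc1ccccc1
F6 | step 7 | 15 with vinyl replaced by 2-oxoethyl | COc1cc(C[C@H]2C(=O)OC[C@@H]2Cc2cc(OC)c(OCc3ccccc3)c(CC=O)c2)ccc1OCc1ccccc1
F7 | step 7 | 15 with vinyl replaced by carboxymethyl | COc1cc(C[C@H]2C(=O)OC[C@@H]2Cc2cc(OC)c(OCc3ccccc3)c(CC(=O)O)c2)ccc1OCc1ccccc1
F8 | step 7 | N-(arylacetyl) imide of F7 with (R)-4-benzyl-1,3-oxazolidin-2-one | COc1cc(C[C@H]2C(=O)OC[C@@H]2Cc2cc(OC)c(OCc3ccccc3)c(CC(=O)N3[C@H](Cc4ccccc4)COC3=O)c2)ccc1OCc1ccccc1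
F9 | step 7 | (2S,3R) anti aldol imide, O-trimethylsilyl ether | COc1cc(C[C@H]2C(=O)OC[C@@H]2Cc2cc(OC)c(OCc3ccccc3)c([C@H](C(=O)N3[C@H](Cc4ccccc4)COC3=O)[C@@H](O[Si](C)(C)C)c3ccc(OCc4ccccc4)c(OC)c3)c2)ccc1OCc1ccccc1
F10 | step 7 | (2S,3R) anti aldol imide, free alcohol | COc1cc(C[C@H]2C(=O)OC[C@@H]2Cc2cc(OC)c(OCc3ccccc3)c([C@H](C(=O)N3[C@H](Cc4ccccc4)COC3=O)[C@@H](O)c3ccc(OCc4ccccc4)c(OC)c3)c2)ccc1OCc1ccccc1
F11 | step 8 | triol from dihydroxylation of the vinyl group of 19 (epimers at the new carbinol carbon) | COc1cc(C[C@H]2C(=O)OC[C@@H]2Cc2cc(OC)c(OCc3ccccc3)c([C@H](C(O)CO)[C@@H](O)c3ccc(OCc4ccccc4)c(OC)c3)c2)ccc1OCc1ccccc1
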